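How much bis adduct does gamma end with, and which of substrate, first product and bis adduct holds the largest part of the substrate at the end of each new flask?

| flask | substrate | partner | remark | time |
|---|---|---|---|---|
| blue | 20 mM | 17 mM | run made earlier |  |
| grey | 20 mM | 24 mM | run made earlier |  |
| violet | 20 mM | 38 mM | run made earlier |  |
| theta | 20 mM | 40.0 mM |  | 40 min |
| gamma | 20 mM | 16.0 mM |  | 40 min |

| run | time / min | bis adduct / % | first product / % | substrate / % |
|---|---|---|---|---|
| blue | 8.00 | 5.5 | 30.6 | 51.5 |
| blue | 15.0 | 6.7 | 23.8 | 47.0 |
| blue | 25.0 | 9.8 | 14.2 | 46.8 |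
| blue | 30.0 | 7.1 | 9.9 | 44.2 |
| blue | 40.0 | 10.4 | 7.4 | 45.6 |
| grey | 3.00 | 8.6 | 34.3 | 55.2 |
| grey | 6.00 | 10.6 | 34.6 | 41.5 |
| grey | 12.0 | 14.6 | 28.9 | 31.4 |
| grey | 20.0 | 18.3 | 20.1 | 31.8 |
| grey | 40.0 | 15.6 | 5.4 | 30.6 |
| violet | 3.00 | 17.3 | 43.7 | 39.3 |
| violet | 6.00 | 25.0 | 39.8 | 24.7 |
| violet | 12.0 | 34.6 | 30.4 | 15.1 |
| violet | 20.0 | 35.7 | 18.0 | 10.7 |
| violet | 40.0 | 37.5 | 6.2 | 10.6 |

(standard deviation of a reading: 1 percentage point)



- which of these holds the largest part of the substrate at the end of theta (first product / substrate / bis adduct)
- which of these holds the largest part of the substrate at the end of gamma (first product / substrate / bis adduct)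
- final bis adduct in gamma, as a percentage of the substrate charged

1. We take plateaus as means of the readings from 20.0 min on. Substrate stands at 45.5% in blue, 31.2% in grey and 10.7% in violet. Bis adduct stands at 9.10% in blue, 16.9% in grey and 36.6% in violet.

2. Grey reads 0.0103 /mM for the bis share, the part of the consumed substrate found as bis adduct, per mM of partner charged. This is a selectivity measure. Blue reads 0.00983 /mM and violet 0.0108 /mM.

3. First way: we scale the logarithm of blue's remaining substrate with partner charged, which leaves 47.7% in gamma. The grey bis share then gives 8.59% bis adduct.

4. Second way: blue and violet bis adduct follow partner charged with exponent 1.73, which gives 8.19% in gamma. The two ways use different bis readings and differ by 0.4 percentage points, less than one reading's scatter, so we commit to 8.39%.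

5. Our 47.7% of substrate for gamma therefore stands above our bis adduct figure and above the last first product reading of blue, 7.4%. With violet's consumption of substrate, the bis share gives theta 36.7% bis adduct, above the last substrate and first product readings of violet.

6. The forecast, reasoning “Gamma (16 mM) resembles blue”, named bis adduct for theta and substrate for gamma, with 8.5% bis adduct in gamma (7% to 10.2%).

7. Gamma ends with 8.00% bis adduct; of the three species asked about, substrate holds the largest part in gamma and bis adduct in theta, as forecast.

    first product → over-reaction product (k = 0.0547 /min)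
    partner → decomposed reagent (k = 0.0706 /min)
    substrate + partner → first product (k = 12.7 /M/min)
    partner + first product → bis adduct (k = 6.61 /M/min)

At 400 min gamma still holds 8.01% bis adduct, with 0.012% of its partner left at 40.0 min. Gamma's own end values put the bis share at 0.00967 /mM. A neighbour of gamma charged with 9.6 mM of partner keeps 66% of its substrate, so the grey bis share gives it 3.31% bis adduct, and that flask ends with 2.99%.

The numbers in the tables were computed with constants of no real substance, noise included.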